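**Retrosynthetic overview**

1. Locants: unprimed = NH-indole (benzene ring A, pyrrole ring B); primed = N-linked indole (five-membered ring C, benzene ring D). The C3–Br and C3'–Br bonds are disconnected first and are installed together at the end by electrophilic bromination of both pyrrole β-positions.
2. Ring B is cut at C3–C3a and N1–C2 (Bartoli). Ring A then carries NO2 at the future C7a, flanked by the C7 methoxy group and by one free CH, the future C3a.
3. Structural feature that carries the plan: in ring D, C5' is para to N1', which is where an N-aryl indoline brominates. Ring C therefore stays saturated (C2'H2–C3'H2) until C5'–Br is in place and is dehydrogenated afterwards.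
4. Key disconnection N1'–C7a': the crowded C4–N1' junction already exists as a secondary aniline. Ring C closes by intramolecular copper-catalysed N-arylation of a 2-(2-iodophenyl)ethyl chain, built from brominated 4-methoxy-3-nitroaniline and 2-iodophenylacetic acid (acylation, then borane).
5. Ring order: A and D are purchased; C is closed in step 4 and aromatised in step 6; B is closed in step 7.

Key step: step 4

Assumption: the target SMILES carries no descriptor for the hindered C4–N1' axis, so the axis is treated as undefined and the route is planned for racemic material. There is no stereocentre to set.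

**Step 1**
Reactants: 1 4-methoxy-3-nitroaniline
Product: 2 2-bromo-4-methoxy-5-nitroaniline
Conditions: NBS (1.0 equiv), MeCN, 0 °C to rt, dark
Reagents that add atoms: N-bromosuccinimide, O=C1CCC(=O)N1Br
Why: In this electrophilic aromatic bromination the amino group directs, its para position is occupied by OMe and one ortho position is wedged between NH2 and NO2, so one equivalent of NBS should enter at the open ortho carbon, the future C5 of the target.

**Step 2**
Reactants: 3 2-iodophenylacetic acid; 2 2-bromo-4-methoxy-5-nitroaniline
Product: 5 N-(2-bromo-4-methoxy-5-nitrophenyl)-2-(2-iodophenyl)acetamide, via 2-iodophenylacetyl chloride 4 (not isolated)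
Conditions: (COCl)2, cat. DMF, CH2Cl2, 0 °C to rt, concentrate; then 2, pyridine, CH2Cl2, 0 °C to rt
Reagents that add atoms: oxalyl chloride, O=C(Cl)C(=O)Cl (supplies the chlorine of intermediate 4; nothing from it remains in 5)
Why: Acid chloride formation under Vilsmeier catalysis followed by pyridine-assisted N-acylation supplies an acyl donor strong enough for the weakly nucleophilic ortho-bromo, meta-nitro aniline, and the halides and the nitro group are inert.

**Step 3**
Reactants: 5 N-(2-bromo-4-methoxy-5-nitrophenyl)-2-(2-iodophenyl)acetamide
Product: 6 2-bromo-N-[2-(2-iodophenyl)ethyl]-4-methoxy-5-nitroaniline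
Conditions: BH3·THF (4 equiv), THF, 0 °C to reflux; then MeOH, aq HCl, 60 °C
Reagents that add atoms: none
Why: In this borane reduction of a secondary amide the electrophilic hydride donor attacks the Lewis basic amide carbonyl and spares the aromatic nitro group, the aryl iodide and the aryl bromide, and the weakly basic aniline nitrogen gives up boron readily in the acidic work-up.

**Step 4**
Reactants: 6 2-bromo-N-[2-(2-iodophenyl)ethyl]-4-methoxy-5-nitroaniline
Product: 7 1-(2-bromo-4-methoxy-5-nitrophenyl)indoline
Conditions: CuI (10 mol %), trans-N,N'-dimethylcyclohexane-1,2-diamine (20 mol %), K3PO4 (2 equiv), toluene, 80–90 °C, Ar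
Reagents that add atoms: none
Why: Diamine-ligated monovalent copper binds the N–H of 6, K3PO4 deprotonates it (the meta-nitro and ortho-bromo groups bring its acidity near that of an amide), and the copper amide activates the tethered C–I bond through a six-membered cupracycle of trivalent copper whose reductive elimination forms N1'–C7a'. The closest known reaction type is the intramolecular Ullmann–Goldberg N-arylation of 2-(2-halophenyl)ethylamines to indolines. Ring C closes as a five-membered ring, formally 5-exo with respect to the departing iodide, and no stereocentre is created. The step needs chemoselectivity for the aryl iodide over the ring A bromide: iodides react much faster with copper amides, only the iodide lies within reach of the tethered nitrogen, and the bromide ortho to the copper-bound nitrogen could only close a strained four-membered metallacycle. Toluene and a potassium base keep the liberated iodide out of solution as KI, which should suppress an aromatic Finkelstein-type bromide/iodide exchange on ring A. Intramolecularity offsets the steric load of the ortho-bromoaryl group, which would make an intermolecular arylation of this nitrogen sluggish.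

**Step 5**
Reactants: 7 1-(2-bromo-4-methoxy-5-nitrophenyl)indoline
Product: 8 5-bromo-1-(2-bromo-4-methoxy-5-nitrophenyl)indoline
Conditions: NBS (1.0 equiv), DMF, 0 °C, dark
Reagents that add atoms: N-bromosuccinimide, O=C1CCC(=O)N1Br
Why: In this electrophilic aromatic bromination the ring constraint holds the N1' lone pair in conjugation with ring D while ring A is twisted away by its ortho bromine and deactivated by NO2, so bromine should enter para to N1' at C5', with C7' shielded by the N-aryl group.

**Step 6**
Reactants: 8 5-bromo-1-(2-bromo-4-methoxy-5-nitrophenyl)indoline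
Product: 9 5-bromo-1-(2-bromo-4-methoxy-5-nitrophenyl)-1H-indole
Conditions: DDQ (1.2 equiv), toluene, rt to 80 °C
Reagents that add atoms: none
Why: DDQ dehydrogenation of an indoline (nitrogen-assisted hydride loss from C2', then proton loss from C3') is driven by the aromaticity gained in ring C, and the nitro, methoxy and bromo groups are inert to the quinone.

**Step 7**
Reactants: 9 5-bromo-1-(2-bromo-4-methoxy-5-nitrophenyl)-1H-indole; 10 vinylmagnesium bromide
Product: 12 5-bromo-4-(5-bromo-1H-indol-1-yl)-7-methoxy-1H-indole, via nitrosoarene 11 (not isolated)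
Conditions: 10 (3.5 equiv), THF, −45 to −40 °C; then sat. aq NH4Cl
Reagents that add atoms: vinylmagnesium bromide (10), C=C[Mg]Br
Why: In the Bartoli indole synthesis the first equivalent attacks a nitro oxygen to give nitrosoarene 11, the second adds to the nitroso oxygen, the ortho methoxy group favours the [3,3]-sigmatropic shift that forms C3–C3a at the only free ortho carbon, and the third acts as base before N1–C2 closure and dehydration, while aryl bromides do not exchange with this Grignard reagent at −40 °C.

**Step 8**
Reactants: 12 5-bromo-4-(5-bromo-1H-indol-1-yl)-7-methoxy-1H-indole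
Product: 13 rivularin B, 3,5-dibromo-4-(3,5-dibromo-1H-indol-1-yl)-7-methoxy-1H-indole
Conditions: NBS (2.05 equiv), DMF, −20 to 0 °C, dark; aq Na2S2O3/NaHCO3 quench
Reagents that add atoms: N-bromosuccinimide, O=C1CCC(=O)N1Br
Why: Electrophilic bromination of indoles goes to the enamine-like β-carbon, so C3 and C3' are the most nucleophilic sites of their ring systems and two equivalents of NBS under acid-free conditions should fill both before C2, C2' or C6 react.

**Compound list**

1 | 4-methoxy-3-nitroaniline | COc1ccc(N)cc1[N+](=O)[O-] | starting material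
2 | 2-bromo-4-methoxy-5-nitroaniline | COc1cc(Br)c(N)cc1[N+](=O)[O-] | intermediate
3 | 2-iodophenylacetic acid | OC(=O)Cc1ccccc1I | starting material
4 | 2-iodophenylacetyl chloride (not isolated) | O=C(Cl)Cc1ccccc1I | intermediate
5 | N-(2-bromo-4-methoxy-5-nitrophenyl)-2-(2-iodophenyl)acetamide | COc1cc(Br)c(NC(=O)Cc2ccccc2I)cc1[N+](=O)[O-] | intermediate
6 | 2-bromo-N-[2-(2-iodophenyl)ethyl]-4-methoxy-5-nitroaniline | COc1cc(Br)c(NCCc2ccccc2I)cc1[N+](=O)[O-] | intermediate
7 | 1-(2-bromo-4-methoxy-5-nitrophenyl)indoline | COc1cc(Br)c(N2CCc3ccccc32)cc1[N+](=O)[O-] | intermediate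
8 | 5-bromo-1-(2-bromo-4-methoxy-5-nitrophenyl)indoline | COc1cc(Br)c(N2CCc3cc(Br)ccc32)cc1[N+](=O)[O-] | intermediate
9 | 5-bromo-1-(2-bromo-4-methoxy-5-nitrophenyl)-1H-indole | COc1cc(Br)c(-n2ccc3cc(Br)ccc32)cc1[N+](=O)[O-] | intermediate
10 | vinylmagnesium bromide | C=C[Mg]Br | starting material
11 | 5-bromo-1-(2-bromo-4-methoxy-5-nitrosophenyl)-1H-indole (nitrosoarene, not isolated) | COc1cc(Br)c(-n2ccc3cc(Br)ccc32)cc1N=O | intermediate
12 | 5-bromo-4-(5-bromo-1H-indol-1-yl)-7-methoxy-1H-indole | COc1cc(Br)c(-n2ccc3cc(Br)ccc32)c2cc[nH]c12 | intermediate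
13 | rivularin B, 3,5-dibromo-4-(3,5-dibromo-1H-indol-1-yl)-7-methoxy-1H-indole | COc1cc(Br)c(-n2cc(Br)c3cc(Br)ccc32)c2c(Br)c[nH]c12 | target

Total step count: 8. Longest linear sequence: 8 steps, from 4-methoxy-3-nitroaniline.

**Steps most likely to fail**

**Step 7 (Bartoli indolization).**
- What may go wrong: methoxy is a weak ortho promoter, so over-reduction of the nitroso stage to aniline or azo-type material may compete. Addition of the Grignard reagent to the electron-poor ring may also compete. The sigmatropic shift has to end at a carbon next to the bulky indolyl group.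
- Fallback: ring B is built from the aniline by ortho-iodination, alkynylation and hydroamination. It sets out from 9 and returns to the route at 13.
- C3' of 9 is first blocked with its final bromine (NBS, 1 equiv, DMF, 0 °C) to give 3,5-dibromo-1-(2-bromo-4-methoxy-5-nitrophenyl)-1H-indole F1.
- Fe powder in AcOH–EtOH at 60 °C reduces the nitro group to 4-bromo-5-(3,5-dibromo-1H-indol-1-yl)-2-methoxyaniline F2.
- NIS with cat. TFA in MeCN iodinates the single open position ortho to NH2 (the para position carries bromine), giving 4-bromo-3-(3,5-dibromo-1H-indol-1-yl)-2-iodo-6-methoxyaniline F3.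
- Sonogashira coupling with ethynyltrimethylsilane (PdCl2(PPh3)2, CuI, Et3N, rt), selective for the iodide, gives 4-bromo-3-(3,5-dibromo-1H-indol-1-yl)-6-methoxy-2-[(trimethylsilyl)ethynyl]aniline F4.
- K2CO3 in MeOH frees 4-bromo-3-(3,5-dibromo-1H-indol-1-yl)-2-ethynyl-6-methoxyaniline F5.
- A 5-endo-dig hydroamination (cat. NaAuCl4, EtOH, rt, or CuI, DMF, 100 °C) closes ring B to 5-bromo-4-(3,5-dibromo-1H-indol-1-yl)-7-methoxy-1H-indole F6.
- One equivalent of NBS in DMF at C3 then gives 13.

**Step 4 (key ring closure).**
- What may go wrong: copper amide formation at the hindered, weakly basic nitrogen may be slow. That would leave room for protodeiodination, bromide/iodide exchange, or intermolecular coupling through the nitro-activated bromide.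
- Fallback: the same N1'–C7a' bond is closed one stage earlier with an amide nitrogen as nucleophile, the substrate class for which CuI/diamine catalysis is best suited. It sets out from 5 and returns at 7.
- Intramolecular Goldberg amidation of 5 (CuI, N,N'-dimethylethylenediamine, K3PO4, toluene, 90 °C, Ar) gives 1-(2-bromo-4-methoxy-5-nitrophenyl)-1,3-dihydro-2H-indol-2-one F7.
- The lactam carbonyl of F7 is then reduced with BH3·THF (THF, reflux, acidic methanol work-up) to indoline 7.

**Step 8 (double β-bromination).**
- What may go wrong: the two β-positions may react at unequal rates because C3 lies peri to the bulky C4 substituent. This could leave C3 incompletely brominated or cause over-bromination at C2 or C6. The N–H 3-bromoindole may also degrade under acid or light during isolation.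
- Fallback: the bromination is run on an N1-carbamate, which tempers ring B, shields C2 and gives a robust, chromatographable tetrabromide. It sets out from 12 and returns at 13.
- Boc2O with cat. DMAP in MeCN gives tert-butyl 5-bromo-4-(5-bromo-1H-indol-1-yl)-7-methoxy-1H-indole-1-carboxylate F8.
- NBS (2.2 equiv, DMF, rt) gives tert-butyl 3,5-dibromo-4-(3,5-dibromo-1H-indol-1-yl)-7-methoxy-1H-indole-1-carboxylate F9.
- Mild methanolysis (K2CO3, MeOH–THF, rt) removes the carbamate without acid to give 13.

**Further compounds**

F1 | step 7 | 3,5-dibromo-1-(2-bromo-4-methoxy-5-nitrophenyl)-1H-indole | COc1cc(Br)c(-n2cc(Br)c3cc(Br)ccc32)cc1[N+](=O)[O-]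
F2 | step 7 | 4-bromo-5-(3,5-dibromo-1H-indol-1-yl)-2-methoxyaniline | COc1cc(Br)c(-n2cc(Br)c3cc(Br)ccc32)cc1N
F3 | step 7 | 4-bromo-3-(3,5-dibromo-1H-indol-1-yl)-2-iodo-6-methoxyaniline | COc1cc(Br)c(-n2cc(Br)c3cc(Br)ccc32)c(I)c1N
F4 | step 7 | 4-bromo-3-(3,5-dibromo-1H-indol-1-yl)-6-methoxy-2-[(trimethylsilyl)ethynyl]aniline | COc1cc(Br)c(-n2cc(Br)c3cc(Br)ccc32)c(C#C[Si](C)(C)C)c1N
F5 | step 7 | 4-bromo-3-(3,5-dibromo-1H-indol-1-yl)-2-ethynyl-6-methoxyaniline | COc1cc(Br)c(-n2cc(Br)c3cc(Br)ccc32)c(C#C)c1N
F6 | step 7 | 5-bromo-4-(3,5-dibromo-1H-indol-1-yl)-7-methoxy-1H-indole | COc1cc(Br)c(-n2cc(Br)c3cc(Br)ccc32)c2cc[nH]c12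
F7 | step 4 | 1-(2-bromo-4-methoxy-5-nitrophenyl)-1,3-dihydro-2H-indol-2-one | COc1cc(Br)c(N2C(=O)Cc3ccccc32)cc1[N+](=O)[O-]
F8 | step 8 | tert-butyl 5-bromo-4-(5-bromo-1H-indol-1-yl)-7-methoxy-1H-indole-1-carboxylate | COc1cc(Br)c(-n2ccc3cc(Br)ccc32)c2ccn(C(=O)OC(C)(C)C)c12
F9 | step 8 | tert-butyl 3,5-dibromo-4-(3,5-dibromo-1H-indol-1-yl)-7-methoxy-1H-indole-1-carboxylate | COc1cc(Br)c(-n2cc(Br)c3cc(Br)ccc32)c2c(Br)cn(C(=O)OC(C)(C)C)c12
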